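**Retrosynthetic overview**
1. Endgame: C20 by methylenation of a C11 ketone; C6–Cl and C5=C16 by ene-chlorination of a 5-methyl-5,6-alkene; 3-OAc/2-OH by C9-hydroxyl-directed epoxidation of a 2,3-alkene and acetate opening at C3.
2. Ten-membered ring last, by ring-closing metathesis (C2=C3) across the cis-2,6 positions (C4, C8) of the oxane. Before that, the γ-lactone (O7–C7) by rhenium-catalysed allylic transposition after methyl (C16) addition to C5=O, and C8–C17 by ketene-acetal addition to the C8 oxocarbenium ion.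
3. Oxane ring O–C4–C5–C6–C7–C8 by oxidative ring expansion of a 2,5-disubstituted furan (furan carbons = C5–C8), the C4 carbinol oxygen adding to C8. Enabling feature: C5 (sp2, bearing C16) and C8 (bonded to the ring oxygen) are 1,4-related through C6–C7, and C4 carries that oxygen, which is the pattern of a furan-2-yl carbinol.
4. Furan joined to ring A at C9 (aryllithium + aldehyde) and extended at C4 (vinylzinc). Ring A from p-benzoquinone monoketal by rhodium-catalysed desymmetrising conjugate addition (C10), two enolate alkylations (C1) and hydride reduction (C14).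
5. Ring order: ring A → furan → oxane (key step) → γ-lactone → ten-membered ring (oxocane bridge).

Key step: step 14

Remark: atoms are cited by briarane numbers (ten-membered ring C1–C10; ring A = C1, C10–C14; C15 on C1; C16 on C5; lactone C7–C8–C17–C19 with C18 on C17; C20 on C11). Stereochemical outcomes are expectations based on the stated models. In the SMILES of the Tebbe reagent the chloride bridge between titanium and aluminium is drawn as a chloronium–aluminate pair.

Step 1
Reactants: 1 1,4-dioxaspiro[4.5]deca-6,9-dien-8-one; 2 (2-methylprop-1-en-1-yl)boronic acid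
Product: 3 (S)-10-(2-methylprop-1-en-1-yl)-1,4-dioxaspiro[4.5]dec-6-en-8-one
Conditions: Rh(acac)(C2H4)2 (3 mol%), (S)-BINAP, dioxane/H2O 10:1, 50 °C
Reagents that add atoms: none
Why: Rhodium-catalysed asymmetric conjugate addition of an alkenylboronic acid (Hayashi–Miyaura type) desymmetrises the dienone; the (S)-BINAP complex should select the alkene face as it does with cyclohexenone and so set C10 (S), the alkenyl group being a latent C9 aldehyde.

Step 2
Reactants: 3 (S)-10-(2-methylprop-1-en-1-yl)-1,4-dioxaspiro[4.5]dec-6-en-8-one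
Product: 4 trans-9-methyl-10-(2-methylprop-1-en-1-yl)-1,4-dioxaspiro[4.5]dec-6-en-8-one
Conditions: LiN(i-Pr)2, THF, −78 °C; MeI, −78 → −30 °C
Reagents that add atoms: iodomethane CI
Why: Kinetic enolate alkylation at the only sp3 α-carbon (C1; the other α-carbon is vinylic and the γ-carbon is the ketal carbon) introduces C15 anti to the C10 substituent, a centre that is re-enolised in step 3.

Step 3
Reactants: 4 trans-9-methyl-10-(2-methylprop-1-en-1-yl)-1,4-dioxaspiro[4.5]dec-6-en-8-one
Product: 5 9-allyl-9-methyl-10-(2-methylprop-1-en-1-yl)-1,4-dioxaspiro[4.5]dec-6-en-8-one (allyl trans to the alkenyl group)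
Conditions: LiN(i-Pr)2, THF, −78 °C; allyl bromide, DMPU, −78 → 0 °C
Reagents that add atoms: allyl bromide C=CCBr
Why: Second enolate alkylation creates the quaternary C1; the allyl group (its first carbon is C2) should enter anti to the adjacent C10 alkenyl group, leaving C15 cis to C9 as in the target.

Step 4
Reactants: 5 9-allyl-9-methyl-10-(2-methylprop-1-en-1-yl)-1,4-dioxaspiro[4.5]dec-6-en-8-one
Product: 7 7-allyl-7-methyl-6-(2-methylprop-1-en-1-yl)-1,4-dioxaspiro[4.5]decan-8-ol (8-OH cis to allyl), via saturated ketone 6 (not isolated)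
Conditions: LiBH(s-Bu)3 (2.4 equiv), t-BuOH (1.0 equiv), THF, −78 → −20 °C; aq. NH4Cl
Reagents that add atoms: none
Why: Conjugate hydride delivery to the β-unsubstituted enone gives the enolate, t-BuOH releases ketone 6, and the bulky trialkylborohydride then attacks C14 from the equatorial side to give the axial alcohol, cis to C2 and trans to C15.

Step 5
Reactants: 7 7-allyl-7-methyl-6-(2-methylprop-1-en-1-yl)-1,4-dioxaspiro[4.5]decan-8-ol
Product: 8 7-allyl-8-hydroxy-7-methyl-1,4-dioxaspiro[4.5]decane-6-carbaldehyde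
Conditions: O3, CH2Cl2/MeOH, pyridine, Sudan Red indicator, −78 °C; Me2S
Reagents that add atoms: ozone [O-][O+]=O
Why: Ozonolysis is selective for the electron-rich trisubstituted alkene over the terminal allyl group and unmasks the C9 aldehyde without touching a stereocentre.

Step 6
Reactants: 8 7-allyl-8-hydroxy-7-methyl-1,4-dioxaspiro[4.5]decane-6-carbaldehyde; 9 2-(diethoxymethyl)furan
Product: 10 [5-(diethoxymethyl)furan-2-yl](7-allyl-8-hydroxy-7-methyl-1,4-dioxaspiro[4.5]decan-6-yl)methanol (C9 epimers)
Conditions: 9 (2.2 equiv), n-BuLi, THF, −78 → 0 °C; then 8, −78 °C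
Reagents that add atoms: none
Why: α-Lithiation of the furan acetal and addition of the aryllithium to the aldehyde joins furan carbon C8 to C9; both C9 epimers are taken on because step 7 removes this centre.

Step 7
Reactants: 10 [5-(diethoxymethyl)furan-2-yl](7-allyl-8-hydroxy-7-methyl-1,4-dioxaspiro[4.5]decan-6-yl)methanol
Product: 11 [5-(diethoxymethyl)furan-2-yl](7-allyl-8-hydroxy-7-methyl-1,4-dioxaspiro[4.5]decan-6-yl)methanone
Conditions: MnO2, CH2Cl2, rt
Reagents that add atoms: none
Why: MnO2 oxidises only the activated furfuryl alcohol, leaving the saturated C14 hydroxyl and the C10 centre untouched under neutral conditions.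

Step 8
Reactants: 11 [5-(diethoxymethyl)furan-2-yl](7-allyl-8-hydroxy-7-methyl-1,4-dioxaspiro[4.5]decan-6-yl)methanone
Product: 12 14-O-acetyl furyl ketone (acetate of 11 at the ring-A hydroxyl)
Conditions: Ac2O, DMAP, Et3N, CH2Cl2, rt
Reagents that add atoms: acetic anhydride CC(=O)OC(C)=O
Why: DMAP-catalysed acylation installs the C14 acetate of the target while it is the only hydroxyl present.

Step 9
Reactants: 12 14-O-acetyl furyl ketone
Product: 13 (9S)-furylcarbinol 14-acetate
Conditions: Zn(BH4)2, Et2O, −30 °C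
Reagents that add atoms: none
Why: Chelation-controlled ketone reduction: zinc should bridge the C9 carbonyl and a C11 ketal oxygen so that hydride enters anti to the quaternary C1, which gives the (9S)-alcohol.

Step 10
Reactants: 13 (9S)-furylcarbinol 14-acetate
Product: 14 9-O-TBS ether of 13
Conditions: TBSOTf, 2,6-lutidine, CH2Cl2, −40 → 0 °C
Reagents that add atoms: tert-butyldimethylsilyl triflate CC(C)(C)[Si](C)(C)OS(=O)(=O)C(F)(F)F
Why: Silylation blocks O9 so that only the C4 hydroxyl can take part in the later furan ring expansion, and keeps O9 distinguishable for the directed epoxidation.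

Step 11
Reactants: 14 9-O-TBS ether of 13
Product: 15 (E)-prop-1-enyl isomer of 14 (C1–CH=CH–CH3)
Conditions: [Ir(cod)(PMePh2)2]PF6 (2 mol%, H2-activated), THF, rt
Reagents that add atoms: none
Why: Iridium hydride-catalysed isomerisation of the terminal allyl group moves the alkene to C2 for the later metathesis (propene is then extruded) and touches no stereocentre.

Step 12
Reactants: 15 (E)-prop-1-enyl isomer of 14
Product: 16 5-substituted furan-2-carbaldehyde (C4 aldehyde)
Conditions: PPTS (cat.), acetone/H2O 10:1, 0 °C → rt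
Reagents that add atoms: water O
Why: The acyclic furfural acetal hydrolyses far faster than the hindered dioxolane or the silyl ether, which frees the C4 aldehyde.

Step 13
Reactants: 16 5-substituted furan-2-carbaldehyde
Product: 17 (4S)-1-(furan-2-yl)prop-2-en-1-ol derivative (C4 carbinol bearing the C3 vinyl group)
Conditions: Zn(CH=CH2)2, (−)-DAIB (10 mol%), toluene, 0 °C
Reagents that add atoms: divinylzinc C=C[Zn]C=C
Why: Amino alcohol-catalysed enantioselective alkenylzinc addition to an aryl aldehyde (Noyori/Oppolzer type); (−)-DAIB should direct vinyl transfer to the Si face and give the (S)-carbinol that becomes C4 of the target.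

Step 14
Reactants: 17 (4S)-furyl vinyl carbinol
Product: 19 6-hydroxy-2H-pyran-3(6H)-one hemiketal (C4 vinyl; C5 ketone; C6=C7; C8 bearing OH and the C9 side chain; C8 anomers), via Z-ene-dione 18 (not isolated)
Conditions: N-bromosuccinimide, NaHCO3, THF/H2O 4:1, 0 °C
Reagents that add atoms: water O
Why: Bromination of the electron-rich furan and addition of water give the 2,5-dihydrofuran, which opens to the (Z)-ene-dione 18 (C5 and C8 ketones, cis C6=C7); the C4 hydroxyl then adds to the C8 carbonyl, forming the O–C8 bond and closing the six-membered oxane ring by 6-exo-trig hemiketalisation. This is the Achmatowicz rearrangement of furan-2-yl carbinols, a ring expansion of the furan to a pyranone. In one operation the flat furan becomes the oxygenated ring core: the C5 ketone (later C5=C16), the C6=C7 alkene (later C6–Cl and C7–O) and the C8 ketal carbon (later the quaternary centre). No stereocentre is fixed here, since both C8 anomers ionise to the same oxocarbenium ion in step 15, and C4 from step 13 is not touched. The step needs oxidation of the furan in preference to the vinyl and propenyl groups, which the much higher reactivity of the furan toward NBS at 0 °C should secure. It also needs ring closure through O4 and not O9, which the silyl ether at C9 secures.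

Step 15
Reactants: 19 pyranone hemiketal; 20 1-methoxy-1-(trimethylsilyloxy)prop-1-ene
Product: 21 methyl 2-(pyranon-6-yl)propanoate with quaternary C8 (C17 epimers)
Conditions: 20 (3 equiv), BF3·OEt2, CH2Cl2, −78 °C
Reagents that add atoms: none
Why: Mukaiyama-type C-glycosylation: BF3 ionises the hemiketal (silylated in situ) to the C8 oxocarbenium ion and the ketene acetal should add anti to the C4 vinyl group, as nucleophiles do with Achmatowicz pyranones, placing C9 cis to C3; C17 forms unselectively and is corrected in step 18.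

Step 16
Reactants: 21 methyl 2-(pyranon-6-yl)propanoate
Product: 22 C5 tertiary allylic alcohol (C5 bearing OH and the C16 methyl; C5 epimers)
Conditions: MeLi, CeCl3, THF, −78 °C
Reagents that add atoms: methyllithium [Li]C
Why: Organocerium 1,2-addition to the enone carbonyl, chemoselective over the ester and acetate groups, introduces C16; the new C5 centre is destroyed in step 17.

Step 17
Reactants: 22 C5 tertiary allylic alcohol
Product: 23 cis-fused γ-lactone with 5-methyl-5,6-alkene (dihydropyran; C4 vinyl; C17 epimers)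
Conditions: Re2O7 (5 mol%), CH2Cl2, rt
Reagents that add atoms: none
Why: Re2O7-catalysed 1,3-transposition of the tertiary allylic alcohol moves the oxygen to C7 and the alkene to C5=C6, and only the C7 epimer cis to the C17 side chain can lactonise with loss of methanol, which drains the equilibrium and sets C7.

Step 18
Reactants: 23 cis-fused γ-lactone diene
Product: 25 bridged tricyclic 2,3-alkene with (17R) configuration and 9-OTBS, via C17-epimeric bridged alkene 24 (not isolated)
Conditions: second-generation Hoveyda–Grubbs catalyst (10 mol%), toluene (1 mM), 80 °C; then DBU, rt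
Reagents that add atoms: none
Why: Ring-closing metathesis of the C4 vinyl and C1 propenyl groups closes the eight-membered oxocane, and with it the ten-membered carbocycle, as the Z-alkene (the C5 methyl and the fused lactone favour the diaxial arrangement of the two arms); DBU then equilibrates C17 to the epimer with C18 anti to the bulky C9 substituent.

Step 19
Reactants: 25 bridged tricyclic 2,3-alkene (9-OTBS)
Product: 26 9-hydroxy bridged alkene
Conditions: HF·pyridine, THF, 0 °C → rt
Reagents that add atoms: none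
Why: Fluoride-mediated desilylation frees the C9 hydroxyl as the directing group while the acetate, lactone and ketal survive.

Step 20
Reactants: 26 9-hydroxy bridged alkene
Product: 27 2,3-epoxide cis to the C9 hydroxyl
Conditions: VO(acac)2 (5 mol%), t-BuOOH, CH2Cl2, 0 °C → rt
Reagents that add atoms: tert-butyl hydroperoxide CC(C)(C)OO
Why: Hydroxyl-directed epoxidation: the C9 hydroxyl lies on the same face of the oxocane as the required C2–O bond, so oxygen delivery from the vanadium alkoxide should give the epoxide cis to it, while the C5=C6 alkene is deactivated by its two allylic C–O bonds.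

Step 21
Reactants: 27 2,3-epoxide
Product: 28 9-O-acetyl 2,3-epoxide
Conditions: Ac2O, DMAP, Et3N, CH2Cl2, rt
Reagents that add atoms: acetic anhydride CC(=O)OC(C)=O
Why: Acylation of the only free hydroxyl installs the C9 acetate before C2–OH is released, so no selective acetylation is needed later.

Step 22
Reactants: 28 9-O-acetyl 2,3-epoxide
Product: 29 3-acetoxy-2-hydroxy compound (trans)
Conditions: AcOH, NaOAc, 60 °C
Reagents that add atoms: acetic acid CC(=O)O
Why: Acetate opens the epoxide by SN2 attack at C3 (C2 is neopentylic) with inversion, which gives the trans 3-acetate/2-alcohol in the acylation pattern of the target.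

Step 23
Reactants: 29 3-acetoxy-2-hydroxy compound
Product: 30 6-chloro-5(16)-ene
Conditions: Ca(OCl)2, CO2 (dry ice), CH2Cl2/H2O, 0 °C, short contact
Reagents that add atoms: calcium hypochlorite [Ca+2].[O-]Cl.[O-]Cl
Why: Ene-type allylic chlorination with HOCl: Cl+ adds to C6 of the trisubstituted alkene and a C16 proton is lost to give the exocyclic alkene, and attack anti to the transannular bridge that covers the other face of the oxane should place Cl cis to O7.

Step 24
Reactants: 30 6-chloro-5(16)-ene
Product: 31 C11 ketone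
Conditions: PPTS, acetone/H2O, 45 °C
Reagents that add atoms: water O
Why: Mild acid hydrolysis of the dioxolane releases the C11 ketone; the acetates, the lactone and the secondary allylic chloride (flanked by an acyloxy carbon) should survive.

Step 25
Reactants: 31 C11 ketone
Product: 32 CNP0248899.1 (target)
Conditions: Cp2Ti(μ-Cl)(μ-CH2)AlMe2 (Tebbe reagent, excess), pyridine, THF/toluene, −40 → 0 °C
Reagents that add atoms: Tebbe reagent C[Al-]1(C)C[Ti](C2C=CC=C2)(C2C=CC=C2)[Cl+]1
Why: Tebbe methylenation (titanium methylidene, oxatitanacyclobutane) converts the ketone to the 11(20)-alkene under non-basic conditions that spare the β-acetoxy group at C9 and the allylic chloride, and ketones react faster than esters at low temperature, so the acetates and the lactone should survive.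

**Compound list**
1 | 1,4-dioxaspiro[4.5]deca-6,9-dien-8-one | O=C1C=CC2(C=C1)OCCO2 | starting material
2 | (2-methylprop-1-en-1-yl)boronic acid | CC(C)=CB(O)O | starting material
3 | (S)-10-(2-methylprop-1-en-1-yl)-1,4-dioxaspiro[4.5]dec-6-en-8-one | O1CCOC12C=CC(=O)C[C@H]2C=C(C)C | intermediate
4 | trans-9-methyl-10-(2-methylprop-1-en-1-yl)-1,4-dioxaspiro[4.5]dec-6-en-8-one | O1CCOC12C=CC(=O)[C@H](C)[C@H]2C=C(C)C | intermediate
5 | 9-allyl-9-methyl-10-(2-methylprop-1-en-1-yl)-1,4-dioxaspiro[4.5]dec-6-en-8-one (allyl trans to alkenyl) | O1CCOC12C=CC(=O)[C@@](CC=C)(C)[C@H]2C=C(C)C | intermediate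
6 | 7-allyl-7-methyl-6-(2-methylprop-1-en-1-yl)-1,4-dioxaspiro[4.5]decan-8-one (not isolated) | O1CCOC12CCC(=O)[C@@](CC=C)(C)[C@H]2C=C(C)C | intermediate
7 | 7-allyl-7-methyl-6-(2-methylprop-1-en-1-yl)-1,4-dioxaspiro[4.5]decan-8-ol (OH cis to allyl) | O1CCOC12CC[C@H](O)[C@@](CC=C)(C)[C@H]2C=C(C)C | intermediate
8 | 7-allyl-8-hydroxy-7-methyl-1,4-dioxaspiro[4.5]decane-6-carbaldehyde | O1CCOC12CC[C@H](O)[C@@](CC=C)(C)[C@H]2C=O | intermediate
9 | 2-(diethoxymethyl)furan | CCOC(OCC)c1ccco1 | starting material
10 | furylcarbinol diol, C9 epimers | O1CCOC12CC[C@H](O)[C@@](CC=C)(C)[C@H]2C(O)c1ccc(C(OCC)OCC)o1 | intermediate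
11 | furyl ketone (C9=O) with free C14 hydroxyl | O1CCOC12CC[C@H](O)[C@@](CC=C)(C)[C@H]2C(=O)c1ccc(C(OCC)OCC)o1 | intermediate
12 | 14-O-acetyl furyl ketone | O1CCOC12CC[C@H](OC(C)=O)[C@@](CC=C)(C)[C@H]2C(=O)c1ccc(C(OCC)OCC)o1 | intermediate
13 | (9S)-furylcarbinol 14-acetate | O1CCOC12CC[C@H](OC(C)=O)[C@@](CC=C)(C)[C@H]2[C@H](O)c1ccc(C(OCC)OCC)o1 | intermediate
14 | 9-O-TBS ether of 13 | O1CCOC12CC[C@H](OC(C)=O)[C@@](CC=C)(C)[C@H]2[C@H](O[Si](C)(C)C(C)(C)C)c1ccc(C(OCC)OCC)o1 | intermediate
15 | (E)-prop-1-enyl isomer of 14 | O1CCOC12CC[C@H](OC(C)=O)[C@@](/C=C/C)(C)[C@H]2[C@H](O[Si](C)(C)C(C)(C)C)c1ccc(C(OCC)OCC)o1 | intermediate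
16 | 5-substituted furan-2-carbaldehyde (C4 aldehyde) | O1CCOC12CC[C@H](OC(C)=O)[C@@](/C=C/C)(C)[C@H]2[C@H](O[Si](C)(C)C(C)(C)C)c1ccc(C=O)o1 | intermediate
17 | (4S)-furyl vinyl carbinol | O1CCOC12CC[C@H](OC(C)=O)[C@@](/C=C/C)(C)[C@H]2[C@H](O[Si](C)(C)C(C)(C)C)c1ccc([C@@H](O)C=C)o1 | intermediate
18 | (Z)-ene-dione with free C4 hydroxyl (not isolated) | O1CCOC12CC[C@H](OC(C)=O)[C@@](/C=C/C)(C)[C@H]2[C@H](O[Si](C)(C)C(C)(C)C)C(=O)/C=C\C(=O)[C@@H](O)C=C | intermediate
19 | 6-hydroxy-2H-pyran-3(6H)-one hemiketal (C8 anomers) | O1CCOC12CC[C@H](OC(C)=O)[C@@](/C=C/C)(C)[C@H]2[C@H](O[Si](C)(C)C(C)(C)C)C3(O)O[C@H](C(=O)C=C3)C=C | intermediate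
20 | 1-methoxy-1-(trimethylsilyloxy)prop-1-ene | CC=C(OC)O[Si](C)(C)C | starting material
21 | pyranone methyl propanoate with quaternary C8 (C17 epimers) | O1CCOC12CC[C@H](OC(C)=O)[C@@](/C=C/C)(C)[C@H]2[C@H](O[Si](C)(C)C(C)(C)C)[C@@]3(C(C)C(=O)OC)O[C@H](C(=O)C=C3)C=C | intermediate
22 | C5 tertiary allylic alcohol (C5 and C17 epimers) | O1CCOC12CC[C@H](OC(C)=O)[C@@](/C=C/C)(C)[C@H]2[C@H](O[Si](C)(C)C(C)(C)C)[C@@]3(C(C)C(=O)OC)O[C@H](C(C)(O)C=C3)C=C | intermediate
23 | cis-fused γ-lactone with 5-methyl-5,6-alkene (C17 epimers) | O1CCOC12CC[C@H](OC(C)=O)[C@@](/C=C/C)(C)[C@H]2[C@H](O[Si](C)(C)C(C)(C)C)[C@@]34O[C@H](C(C)=C[C@@H]3OC(=O)C4C)C=C | intermediate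
24 | bridged tricyclic (Z)-2,3-alkene, C17 epimers (not isolated) | C[C@@]12/C=C\[C@@H]3O[C@@]4([C@@H](O[Si](C)(C)C(C)(C)C)[C@H]1C5(OCCO5)CC[C@@H]2OC(C)=O)C(C)C(=O)O[C@H]4C=C3C | intermediate
25 | bridged tricyclic (Z)-2,3-alkene, (17R), 9-OTBS | C[C@@]12/C=C\[C@@H]3O[C@@]4([C@@H](O[Si](C)(C)C(C)(C)C)[C@H]1C5(OCCO5)CC[C@@H]2OC(C)=O)[C@@H](C)C(=O)O[C@H]4C=C3C | intermediate
26 | 9-hydroxy bridged alkene | C[C@@]12/C=C\[C@@H]3O[C@@]4([C@@H](O)[C@H]1C5(OCCO5)CC[C@@H]2OC(C)=O)[C@@H](C)C(=O)O[C@H]4C=C3C | intermediate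
27 | 2,3-epoxide cis to 9-OH | O1CCOC12CC[C@H](OC(C)=O)[C@@]5(C)[C@H]2[C@H](O)[C@@]34O[C@H](C(C)=C[C@@H]3OC(=O)[C@@H]4C)[C@@H]6O[C@H]56 | intermediate
28 | 9-O-acetyl 2,3-epoxide | O1CCOC12CC[C@H](OC(C)=O)[C@@]5(C)[C@H]2[C@H](OC(C)=O)[C@@]34O[C@H](C(C)=C[C@@H]3OC(=O)[C@@H]4C)[C@@H]6O[C@H]56 | intermediate
29 | 3-acetoxy-2-hydroxy compound (5-methyl-5,6-ene; C11 ketal) | O1CCOC12CC[C@H](OC(C)=O)[C@@]5(C)[C@H]2[C@H](OC(C)=O)[C@@]34O[C@H](C(C)=C[C@@H]3OC(=O)[C@@H]4C)[C@@H](OC(C)=O)[C@@H]5O | intermediate
30 | 6-chloro-5(16)-ene (C11 ketal) | O1CCOC12CC[C@H](OC(C)=O)[C@@]5(C)[C@H]2[C@H](OC(C)=O)[C@@]34O[C@H](C(=C)[C@H](Cl)[C@@H]3OC(=O)[C@@H]4C)[C@@H](OC(C)=O)[C@@H]5O | intermediate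
31 | C11 ketone | O=C1CC[C@H](OC(C)=O)[C@@]2(C)[C@H]1[C@H](OC(C)=O)[C@@]34O[C@H](C(=C)[C@H](Cl)[C@@H]3OC(=O)[C@@H]4C)[C@@H](OC(C)=O)[C@@H]2O | intermediate
32 | CNP0248899.1: 3,9,14-triacetoxy-6-chloro-2-hydroxy-4,8-epoxybriara-5(16),11(20)-dien-19,7-olide | C=C1CC[C@H](OC(C)=O)[C@@]2(C)[C@H]1[C@H](OC(C)=O)[C@@]13O[C@H](C(=C)[C@H](Cl)[C@@H]1OC(=O)[C@@H]3C)[C@@H](OC(C)=O)[C@@H]2O | target

Total step count: 25. Longest linear sequence: 25 steps (1 → 32).

**Steps most likely to fail**

Step 18 (ring-closing metathesis). The cyclisation may be slow or give oligomers, because one alkene sits on the quaternary C1 and both arms must be axial on the dihydropyran. Fallback from 23: OsO4 (cat.)/NaIO4 would cleave the vinyl and propenyl groups to the dialdehyde F2. Intramolecular McMurry coupling with low-valent titanium (TiCl3, Zn–Cu, DME, reflux, high dilution) would then form the C2=C3 alkene, and the DBU equilibration of step 18 would bring the route back at 25.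

Step 20 (directed epoxidation). Oxygen may be delivered to the C5=C6 alkene or to the wrong face of C2=C3 if the C9 alkoxide cannot reach across the oxocane. Fallback from 26, without a directing group: acetylation (Ac2O, DMAP) would give the 9-acetate F3. OsO4/NMO dihydroxylation from the more open outer face would give the cis-2,3-diol F4. Selective acetylation of the less hindered C3 hydroxyl (Ac2O, collidine) would give the 3-monoacetate F5. Dess–Martin oxidation would give the C2 ketone F6. Reduction with NaBH4/CeCl3, hydride again entering from the outer face, would invert C2 and return to the route at 29.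

Step 15 (C-glycosylation). Ionisation at the hindered tertiary centre may be sluggish, the facial selectivity at C8 may be poor, or the ketene acetal may add to C7 in a conjugate fashion. Fallback from 19, through its ring-opened keto tautomer: Horner–Wadsworth–Emmons olefination of the C8 ketone with methyl 2-(dimethoxyphosphoryl)propanoate (LiCl, DBU, MeCN) would give the open-chain enoate F1. Base-mediated oxa-conjugate addition of the C4 hydroxyl to C8 (cat. KOt-Bu, THF, equilibrating conditions, epimers separated) would then close the oxane and return to the route at 21.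

Further compounds
F1 | step 15 | open-chain enoate (C8=C17) with free C4 hydroxyl and C5 ketone | O1CCOC12CC[C@H](OC(C)=O)[C@@](/C=C/C)(C)[C@H]2[C@H](O[Si](C)(C)C(C)(C)C)C(=C(C)C(=O)OC)/C=C\C(=O)[C@@H](O)C=C
F2 | step 18 | C2,C3-dialdehyde of the lactone | O1CCOC12CC[C@H](OC(C)=O)[C@@](C=O)(C)[C@H]2[C@H](O[Si](C)(C)C(C)(C)C)[C@@]34O[C@H](C(C)=C[C@@H]3OC(=O)C4C)C=O
F3 | step 20 | 9-O-acetyl bridged 2,3-alkene | C[C@@]12/C=C\[C@@H]3O[C@@]4([C@@H](OC(C)=O)[C@H]1C5(OCCO5)CC[C@@H]2OC(C)=O)[C@@H](C)C(=O)O[C@H]4C=C3C
F4 | step 20 | cis-2,3-diol (both hydroxyls on the outer face) | O1CCOC12CC[C@H](OC(C)=O)[C@@]5(C)[C@H]2[C@H](OC(C)=O)[C@@]34O[C@H](C(C)=C[C@@H]3OC(=O)[C@@H]4C)[C@@H](O)[C@H]5O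
F5 | step 20 | 3-O-acetyl cis-diol | O1CCOC12CC[C@H](OC(C)=O)[C@@]5(C)[C@H]2[C@H](OC(C)=O)[C@@]34O[C@H](C(C)=C[C@@H]3OC(=O)[C@@H]4C)[C@@H](OC(C)=O)[C@H]5O
F6 | step 20 | 3-acetoxy C2 ketone | O1CCOC12CC[C@H](OC(C)=O)[C@@]5(C)[C@H]2[C@H](OC(C)=O)[C@@]34O[C@H](C(C)=C[C@@H]3OC(=O)[C@@H]4C)[C@@H](OC(C)=O)C5=O
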